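**Retrosynthetic overview**
1. CIML C (20) ⇐ macrocyclic 2-ynoate 19 by cis-semihydrogenation, so the Z-enoate appears only in the last step.
2. 19 ⇐ acyclic bis(vinyl carbinol) ester 17 in one flask: ring-closing metathesis at C6=C7 closes the 22-membered lactone ring first, then hydroxyl-directed epoxidation closes the oxirane.
3. 17 ⇐ ester aldehyde 15 by catalytic asymmetric vinylation (C8); 15 ⇐ ynoic acid 14 + hydroxy aldehyde 5 (ester bond, C21 from the chiral pool).
4. 14 ⇐ (S)-epichlorohydrin + acetylene + CO2 (C5 from the chiral pool); 5 ⇐ 11-bromoundec-1-ene + (R)-propylene oxide, then hydroformylation.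

Assumption: the target is the (2Z,5S,6R,7R,8S,21R) isomer read from the SMILES; macrolide numbering is used (C1 = lactone C=O, C21 = lactone carbinol carbon, C22 = methyl).

**Step 1**
Reactants: 1 11-bromoundec-1-ene; 2 (R)-2-methyloxirane
Product: 4 (R)-tetradec-13-en-2-ol, via undec-10-enylmagnesium bromide 3 (not isolated)
Conditions: Mg, THF, 40 °C; then CuI (10 mol%), 2, −30 → 0 °C; aq. NH4Cl
Reagents that add atoms: none
Why: Cu-catalysed SN2 opening of the terminal epoxide by the Grignard reagent at CH2 leaves the C–O stereocentre untouched, so C21 is (R) from the chiral pool.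

**Step 2**
Reactants: 4 (R)-tetradec-13-en-2-ol
Product: 5 (R)-14-hydroxypentadecanal
Conditions: Rh(acac)(CO)2 (0.5 mol%), BiPhePhos (1.5 mol%), CO/H2 (1:1, 10 bar), toluene, 70 °C
Reagents that add atoms: carbon monoxide, [C-]#[O+]
Why: Rh/bisphosphite hydroformylation is strongly linear-selective for terminal alkenes and tolerates the remote secondary alcohol, adding C8 as the aldehyde without touching a stereocentre.

**Step 3**
Reactants: 6 (S)-2-(chloromethyl)oxirane; 7 acetylene
Product: 9 (S)-1-chloropent-4-yn-2-ol, via lithium acetylide 8 (not isolated)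
Conditions: 7, n-BuLi, THF, −78 °C; BF3·OEt2, then 6, −78 °C; aq. NH4Cl
Reagents that add atoms: none
Why: Yamaguchi–Hirao alkynylation opens the BF3-activated epoxide at its CH2 terminus while C–Cl is inert at −78 °C, so the (S)-centre (future C5) is carried over unchanged.

**Step 4**
Reactants: 9 (S)-1-chloropent-4-yn-2-ol
Product: 11 (S)-hex-1-en-5-yn-3-ol, via (S)-2-(prop-2-yn-1-yl)oxirane 10 (not isolated)
Conditions: Me3S+ I− (4.5 equiv), n-BuLi (4.4 equiv), THF, −20 °C → rt
Reagents that add atoms: trimethylsulfonium iodide, C[S+](C)C.[I-]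
Why: base closes the chlorohydrin to epoxide 10, dimethylsulfonium methylide opens it at CH2 and the betaine eliminates Me2S (Corey–Chaykovsky-type one-carbon homologation of an epoxide to an allylic alcohol); the carbinol C–O bond is never broken, so C5 stays (S).

**Step 5**
Reactants: 11 (S)-hex-1-en-5-yn-3-ol
Product: 12 (S)-triethyl(hex-1-en-5-yn-3-yloxy)silane
Conditions: TESCl, imidazole, CH2Cl2, 0 °C
Reagents that add atoms: chlorotriethylsilane, CC[Si](Cl)(CC)CC
Why: standard silylation masks the C5 hydroxyl for carboxylation and esterification, and the TES ether is labile enough to be cleaved in the acidic work-up of step 8.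

**Step 6**
Reactants: 12 (S)-triethyl(hex-1-en-5-yn-3-yloxy)silane
Product: 14 (5S)-5-(triethylsilyloxy)hept-6-en-2-ynoic acid, via lithium alkynide 13 (not isolated)
Conditions: n-BuLi, THF, −78 °C; CO2 (g); cold dil. HCl to pH 3, brief
Reagents that add atoms: carbon dioxide, O=C=O
Why: deprotonation of the terminal alkyne and carboxylation of the lithium alkynide installs C1, and brief cold acidification keeps the TES ether.

**Step 7**
Reactants: 14 (5S)-5-(triethylsilyloxy)hept-6-en-2-ynoic acid; 5 (R)-14-hydroxypentadecanal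
Product: 15 (2R)-15-oxopentadecan-2-yl (5S)-5-(triethylsilyloxy)hept-6-en-2-ynoate
Conditions: DCC, DMAP (10 mol%), CH2Cl2, −20 → 0 °C
Reagents that add atoms: none
Why: Steglich esterification acylates the only hydroxyl of 5 with retention at C21, while the aldehyde and the silyl ether are inert.

**Step 8**
Reactants: 15 (2R)-15-oxopentadecan-2-yl (5S)-5-(triethylsilyloxy)hept-6-en-2-ynoate
Product: 17 (2R,15S)-15-hydroxyheptadec-16-en-2-yl (5S)-5-hydroxyhept-6-en-2-ynoate, via TES-protected allylic alcohol 16 (not isolated)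
Conditions: pre-formed salt-free Zn(CH=CH2)2 (2.5 equiv), (+)-DAIB (10 mol%), toluene, 0 °C; then 1 M HCl/THF, rt
Reagents that add atoms: divinylzinc, C=C[Zn]C=C
Why: amino-alcohol-catalysed organozinc addition to the aldehyde, in which (+)-DAIB (mirror image of the Si-selective (−)-DAIB system) delivers vinyl to the Re face to set C8 as (S); the organozinc spares ester and ynoate, and the HCl work-up removes the TES group.

**Step 9**
Reactants: 17 (2R,15S)-15-hydroxyheptadec-16-en-2-yl (5S)-5-hydroxyhept-6-en-2-ynoate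
Product: 19 (5S,6R,7R,8S,21R)-6,7-epoxy-5,8-dihydroxydocos-2-yn-21-olide, via macrocyclic enediol 18 (not isolated)
Conditions: Grubbs II (5 mol%), 1,4-benzoquinone (10 mol%), CH2Cl2 (1 mM), 40 °C; then 0 °C, NaHCO3, mCPBA (2.5 equiv), 0 °C → rt
Reagents that add atoms: meta-chloroperoxybenzoic acid, OOC(=O)c1cccc(Cl)c1
Why: Proposed new method: the Ru carbene joins the two vinyl carbinols into the 22-membered ring (macrocyclic RCM of bis-allylic alcohols, E favoured by the two flanking CH(OH) groups), and mCPBA added to the same flask is hydrogen-bonded by the two locally C2-related (S)-carbinols of 18, which in their H-eclipsed rotamers both present the same alkene face, so syn delivery gives the threo,threo (6R,7R)-oxirane; the closest known types are macrocyclic RCM and the Henbest epoxidation of E-allylic alcohols, whose threo preference is only about 2:1 per carbinol, so the minor erythro,erythro isomer is removed by chromatography.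

**Step 10**
Reactants: 19 (5S,6R,7R,8S,21R)-6,7-epoxy-5,8-dihydroxydocos-2-yn-21-olide
Product: 20 CIML C, (2Z,5S,6R,7R,8S,21R)-6,7-epoxy-5,8-dihydroxydocos-2-en-21-olide
Conditions: H2 (1 atm), Lindlar catalyst (Pd/CaCO3, Pb), quinoline, EtOAc, rt
Reagents that add atoms: none
Why: Lindlar syn-semihydrogenation of the ynoate gives the (Z)-enoate only at the very end, so the lactonisation-prone δ-hydroxy cis-enoate is never carried through a step; epoxide, hydroxyls and lactone are inert to neutral H2/Pd–Pb.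

**Compound list**
1 | 11-bromoundec-1-ene | C=CCCCCCCCCCBr | starting material
2 | (R)-2-methyloxirane | C[C@@H]1CO1 | starting material
3 | undec-10-en-1-ylmagnesium bromide | C=CCCCCCCCCC[Mg]Br | intermediate
4 | (R)-tetradec-13-en-2-ol | C[C@@H](O)CCCCCCCCCCC=C | intermediate
5 | (R)-14-hydroxypentadecanal | C[C@@H](O)CCCCCCCCCCCCC=O | intermediate
6 | (S)-2-(chloromethyl)oxirane | ClC[C@@H]1CO1 | starting material
7 | acetylene | C#C | starting material
8 | lithium acetylide | [Li]C#C | intermediate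
9 | (S)-1-chloropent-4-yn-2-ol | ClC[C@@H](O)CC#C | intermediate
10 | (S)-2-(prop-2-yn-1-yl)oxirane | C#CC[C@H]1CO1 | intermediate
11 | (S)-hex-1-en-5-yn-3-ol | C=C[C@@H](O)CC#C | intermediate
12 | (S)-triethyl(hex-1-en-5-yn-3-yloxy)silane | C=C[C@@H](O[Si](CC)(CC)CC)CC#C | intermediate
13 | (S)-[4-(triethylsilyloxy)hex-5-en-1-yn-1-yl]lithium | [Li]C#CC[C@H](O[Si](CC)(CC)CC)C=C | intermediate
14 | (5S)-5-(triethylsilyloxy)hept-6-en-2-ynoic acid | C=C[C@@H](O[Si](CC)(CC)CC)CC#CC(=O)O | intermediate
15 | (2R)-15-oxopentadecan-2-yl (5S)-5-(triethylsilyloxy)hept-6-en-2-ynoate | C=C[C@@H](O[Si](CC)(CC)CC)CC#CC(=O)O[C@H](C)CCCCCCCCCCCCC=O | intermediate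
16 | (2R,15S)-15-hydroxyheptadec-16-en-2-yl (5S)-5-(triethylsilyloxy)hept-6-en-2-ynoate | C=C[C@@H](O[Si](CC)(CC)CC)CC#CC(=O)O[C@H](C)CCCCCCCCCCCC[C@H](O)C=C | intermediate
17 | (2R,15S)-15-hydroxyheptadec-16-en-2-yl (5S)-5-hydroxyhept-6-en-2-ynoate | C=C[C@@H](O)CC#CC(=O)O[C@H](C)CCCCCCCCCCCC[C@H](O)C=C | intermediate
18 | (5S,6E,8S,21R)-5,8-dihydroxydocos-6-en-2-yn-21-olide | C[C@@H]1CCCCCCCCCCCC[C@H](O)/C=C/[C@@H](O)CC#CC(=O)O1 | intermediate
19 | (5S,6R,7R,8S,21R)-6,7-epoxy-5,8-dihydroxydocos-2-yn-21-olide | C[C@@H]1CCCCCCCCCCCC[C@H](O)[C@H]2O[C@@H]2[C@@H](O)CC#CC(=O)O1 | intermediate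
20 | CIML C, (2Z,5S,6R,7R,8S,21R)-6,7-epoxy-5,8-dihydroxydocos-2-en-21-olide | C[C@@H]1CCCCCCCCCCCC[C@H](O)[C@H]2O[C@@H]2[C@@H](O)C/C=C\C(=O)O1 | target

**Totals**
Total step count: 10. Longest linear sequence: 8 steps (steps 3 to 10, from (S)-epichlorohydrin).

**Steps most likely to fail**

Step 9 (one-flask ring closure and epoxidation). The directed epoxidation of an E-allylic diol is only modestly threo-selective, and Ru residues may interfere with the peracid. Fallback, from 17 back to 19: run the metathesis alone and isolate the macrocyclic enediol 18. Silylate it with TESCl/imidazole to (5S,6E,8S,21R)-5,8-bis(triethylsilyloxy)docos-6-en-2-yn-21-olide F1. Epoxidise F1 under reagent control with the D-fructose-derived Shi ketone (Oxone, K2CO3, MeCN/DMM/buffer, 0 °C), which gives (R,R)-epoxides from E-alkenes, to obtain (5S,6S,7S,8S,21R)-6,7-epoxy-5,8-bis(triethylsilyloxy)docos-2-yn-21-olide F2. HF·pyridine/pyridine in THF at 0 °C then returns 19. The face is now chosen by the catalyst on a protected alkene instead of by the substrate hydroxyls.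

Step 8 (asymmetric vinylation). The ee with an unbranched aldehyde may be insufficient, and the ynoate is a possible side-reaction site. Fallback, from 15 back to 17: add vinylmagnesium bromide at −78 °C to give the C15-epimeric alcohols (2R,15RS)-15-hydroxyheptadec-16-en-2-yl (5S)-5-(triethylsilyloxy)hept-6-en-2-ynoate F3. Resolve them by Sharpless kinetic resolution (Ti(OiPr)4, D-(−)-DIPT, TBHP, 4 Å MS, CH2Cl2, −20 °C). The (15R)-epimer is consumed as the epoxy alcohol (2R,15R)-15-hydroxy-15-[(2S)-oxiran-2-yl]pentadecan-2-yl (5S)-5-(triethylsilyloxy)hept-6-en-2-ynoate F4, and the slow-reacting (15S)-alcohol 16 is recovered (at most 50%). HCl/THF converts 16 into 17. Stereocontrol at C8 thus comes from resolution rather than from asymmetric C–C bond formation.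

Step 10 (final semihydrogenation). Over-reduction is possible, and the free C5 hydroxyl may attack the new cis-enoate on the basic catalyst to give the δ-lactone. Fallback, from 19 back to 20: mask the diol with TBSOTf/2,6-lutidine as (5S,6S,7S,8S,21R)-5,8-bis(tert-butyldimethylsilyloxy)-6,7-epoxydocos-2-yn-21-olide F5. Semihydrogenate F5 (Lindlar, quinoline) to (2Z,5S,6S,7S,8S,21R)-5,8-bis(tert-butyldimethylsilyloxy)-6,7-epoxydocos-2-en-21-olide F6. Release the diol last with HF·pyridine/pyridine in THF at 0 °C to give 20. The endgame changes from a protecting-group-free reduction to reduction of a fully masked macrocycle.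

**Further compounds**
F1 | step 9 | (5S,6E,8S,21R)-5,8-bis(triethylsilyloxy)docos-6-en-2-yn-21-olide | C[C@@H]1CCCCCCCCCCCC[C@H](O[Si](CC)(CC)CC)/C=C/[C@@H](O[Si](CC)(CC)CC)CC#CC(=O)O1
F2 | step 9 | (5S,6S,7S,8S,21R)-6,7-epoxy-5,8-bis(triethylsilyloxy)docos-2-yn-21-olide | C[C@@H]1CCCCCCCCCCCC[C@H](O[Si](CC)(CC)CC)[C@H]2O[C@@H]2[C@@H](O[Si](CC)(CC)CC)CC#CC(=O)O1
F3 | step 8 | (2R,15RS)-15-hydroxyheptadec-16-en-2-yl (5S)-5-(triethylsilyloxy)hept-6-en-2-ynoate | C=C[C@@H](O[Si](CC)(CC)CC)CC#CC(=O)O[C@H](C)CCCCCCCCCCCCC(O)C=C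
F4 | step 8 | (2R,15R)-15-hydroxy-15-[(2S)-oxiran-2-yl]pentadecan-2-yl (5S)-5-(triethylsilyloxy)hept-6-en-2-ynoate | C=C[C@@H](O[Si](CC)(CC)CC)CC#CC(=O)O[C@H](C)CCCCCCCCCCCC[C@@H](O)[C@@H]1CO1
F5 | step 10 | (5S,6S,7S,8S,21R)-5,8-bis(tert-butyldimethylsilyloxy)-6,7-epoxydocos-2-yn-21-olide | C[C@@H]1CCCCCCCCCCCC[C@H](O[Si](C)(C)C(C)(C)C)[C@H]2O[C@@H]2[C@@H](O[Si](C)(C)C(C)(C)C)CC#CC(=O)O1
F6 | step 10 | (2Z,5S,6S,7S,8S,21R)-5,8-bis(tert-butyldimethylsilyloxy)-6,7-epoxydocos-2-en-21-olide | C[C@@H]1CCCCCCCCCCCC[C@H](O[Si](C)(C)C(C)(C)C)[C@H]2O[C@@H]2[C@@H](O[Si](C)(C)C(C)(C)C)C/C=C\C(=O)O1
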